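**Retrosynthetic overview**
1. Target ⇒ phloroglucinol + 11-(2-hydroxyphenyl)undecanoic acid, by disconnecting the aryl ketone C–C bond (Friedel–Crafts, last step).
2. That acid ⇒ methyl (E)-11-(2-hydroxyphenyl)undec-9-enoate, by alkene hydrogenation and ester hydrolysis.
3. The ortho-alkenylphenol ⇒ the branched allyl phenyl ether methyl 9-phenoxyundec-10-enoate, by retro aromatic Claisen.
4. Key disconnection: the C9–O(aryl) bond of that ether ⇒ the O–H of phenol + methyl undec-10-ynoate, by a new redox-neutral Rh-catalysed hydroaryloxylation.
5. No ring is formed. Ring B (2-hydroxyphenyl) is bought as phenol and joined first; ring A is bought as phloroglucinol and joined last.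

Assumption: the target SMILES has no stereocentre and no stereogenic double bond. The compound is therefore achiral and needs no enantiocontrol. The transient stereocentres of the allyl aryl ether and of the dienone are formed racemic and erased within the same step.

**Step 1**
Reactants: 1 phenol; 2 methyl undec-10-ynoate
Product: 6 methyl (E)-11-(2-hydroxyphenyl)undec-9-enoate, via allenyl ester 3 (not isolated), via branched allyl phenyl ether 4 (not isolated), via ortho-dienone 5 (not isolated)
Conditions: [Rh(cod)Cl]2 (2.5 mol%), DPEphos (6 mol%), (PhO)2P(O)OH (10 mol%), 1 (2 equiv), ClCH2CH2Cl, 80 °C, 16 h; short SiO2 plug, evaporate; PhNEt2, 190 °C, 6 h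
Reagents that add atoms: none
Why: Proposed new method: monovalent rhodium/DPEphos and the phosphoric acid co-catalyst give a trivalent rhodium hydride that isomerises alkyne 2 to allene 3 (hydrometalation/β-hydride elimination), re-adds to 3 to form a π-allyl rhodium species and closes the C9–O bond with phenol at the more substituted allyl terminus (hydroaryloxylation) to give racemic ether 4, which should not re-ionise because phenoxide is a poorer leaving group than carboxylate, and the thermal aromatic Claisen rearrangement of 4 ([3,3] shift, chair transition state with the chain equatorial, through dienone 5, then rearomatisation) carries the chain only to the ortho carbon as the linear E-alkenylphenol 6 and erases the stereocentre; the closest known reaction type is the rhodium-catalysed redox-neutral, branched-selective addition of carboxylic acids and aliphatic alcohols to terminal alkynes and allenes, whose O–H acidities bracket that of phenol (pKa about 10) but which has not been shown for a simple phenol or coupled to a Claisen shift.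

**Step 2**
Reactants: 6 methyl (E)-11-(2-hydroxyphenyl)undec-9-enoate
Product: 8 11-(2-hydroxyphenyl)undecanoic acid, via saturated methyl ester 7 (not isolated)
Conditions: H2 (1 atm), Pd/C (10 wt%), MeOH, rt, 6 h; then LiOH (4 equiv), H2O, 40 °C, 4 h; filter; 1 M HCl
Reagents that add atoms: lithium hydroxide, [Li+].[OH-]
Why: Heterogeneous catalytic hydrogenation saturates the isolated disubstituted alkene without touching the phenol ring or the ester (any Z or positional alkene isomers from step 1 converge on 7), and BAC2 saponification followed by acidification frees the acid, with no stereocentre involved.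

**Step 3**
Reactants: 8 11-(2-hydroxyphenyl)undecanoic acid; 9 phloroglucinol (anhydrous)
Product: 10 11-(2-hydroxyphenyl)-1-(2,4,6-trihydroxyphenyl)undecan-1-one (target)
Conditions: BF3·OEt2 (neat, 10 equiv), 9 (3 equiv), 85 °C, 3 h; then ice-water
Reagents that add atoms: none
Why: In this Friedel–Crafts (Nencki-type) C-acylation with a free carboxylic acid, BF3 activates the acid and binds the water formed, phloroglucinol in excess is far more carbon-nucleophilic than the monophenol ring B, and the hydrogen-bonded, deactivated ketone product resists a second acylation.

**Compound list**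
1 | phenol | Oc1ccccc1 | starting material
2 | methyl undec-10-ynoate | C#CCCCCCCCCC(=O)OC | starting material
3 | methyl undeca-9,10-dienoate | C=C=CCCCCCCCC(=O)OC | intermediate
4 | methyl 9-phenoxyundec-10-enoate (racemic) | C=CC(CCCCCCCC(=O)OC)Oc1ccccc1 | intermediate
5 | methyl (E)-11-(6-oxocyclohexa-2,4-dien-1-yl)undec-9-enoate (racemic) | O=C1C=CC=CC1C/C=C/CCCCCCCC(=O)OC | intermediate
6 | methyl (E)-11-(2-hydroxyphenyl)undec-9-enoate | Oc1ccccc1C/C=C/CCCCCCCC(=O)OC | intermediate
7 | methyl 11-(2-hydroxyphenyl)undecanoate | Oc1ccccc1CCCCCCCCCCC(=O)OC | intermediate
8 | 11-(2-hydroxyphenyl)undecanoic acid | Oc1ccccc1CCCCCCCCCCC(=O)O | intermediate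
9 | phloroglucinol (benzene-1,3,5-triol) | Oc1cc(O)cc(O)c1 | starting material
10 | 11-(2-hydroxyphenyl)-1-(2,4,6-trihydroxyphenyl)undecan-1-one (achiral) | O=C(CCCCCCCCCCc1ccccc1O)c1c(O)cc(O)cc1O | target

**Total step count:** 3 (three isolations; steps 1 and 2 are each telescoped two-stage operations).
**Longest linear sequence:** 3.

**Steps most likely to fail**

Step 1 (the proposed new step).
- Risks: linear instead of branched ether, which after the Claisen shift would give the wrong, branched side chain. Other risks are C- instead of O-allylation of phenol, alkyne oligomerisation, and rhodium hydride isomerisation of 4 to a vinyl ether before the Claisen stage.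
- Fallback with known chemistry, setting out from 2: hydroborate the alkyne with pinacolborane (5 mol% dicyclohexylborane, neat, rt) to methyl (E)-11-(4,4,5,5-tetramethyl-1,3,2-dioxaborolan-2-yl)undec-10-enoate F1. Couple this with 2-bromophenol in a Suzuki–Miyaura reaction (Pd(dppf)Cl2, K3PO4, dioxane/H2O, 80 °C) to methyl (E)-11-(2-hydroxyphenyl)undec-10-enoate F2. Put F2 through the unchanged conditions of step 2, whose hydrogenation stage brings it back to the route at 7.

Step 3.
- Risks: over-acylation of ring A, acylation at the ring B phenol leading to oligomers, poor solubility of 9, and a sluggish reaction with the long-chain acid.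
- Fallback, setting out from 8: acylate the soluble, more reactive 1,3,5-trimethoxybenzene with 8 in P2O5/MeSO3H (1:10 w/w, rt to 40 °C) to 11-(2-hydroxyphenyl)-1-(2,4,6-trimethoxyphenyl)undecan-1-one F4. Then cleave the three methyl ethers with BBr3 (CH2Cl2, −78 °C to reflux), which comes back to the route at 10.

Step 2.
- Risk: poisoning of Pd/C by traces of phosphine, amine or rhodium carried over from step 1, leaving alkene that would not survive BF3.
- Fallback, setting out from 6: reverse the order and drop the metal. Saponify first (LiOH, THF/H2O, rt, then HCl) to (E)-11-(2-hydroxyphenyl)undec-9-enoic acid F3. Then reduce the alkene with diimide generated from 2-nitrobenzenesulfonyl hydrazide and Et3N (CH2Cl2, rt), which comes back to the route at 8.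

**Further compounds**
F1 | step 1 | methyl (E)-11-(4,4,5,5-tetramethyl-1,3,2-dioxaborolan-2-yl)undec-10-enoate | COC(=O)CCCCCCCC/C=C/B1OC(C)(C)C(C)(C)O1
F2 | step 1 | methyl (E)-11-(2-hydroxyphenyl)undec-10-enoate | COC(=O)CCCCCCCC/C=C/c1ccccc1O
F3 | step 2 | (E)-11-(2-hydroxyphenyl)undec-9-enoic acid | Oc1ccccc1C/C=C/CCCCCCCC(=O)O
F4 | step 3 | 11-(2-hydroxyphenyl)-1-(2,4,6-trimethoxyphenyl)undecan-1-one | COc1cc(OC)c(C(=O)CCCCCCCCCCc2ccccc2O)c(OC)c1
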